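**Plan**

- The retrosynthesis first cuts the depside ester bond between O-4' of ring B and the C-1 carbonyl of ring A, with the two ring-A phenols masked as benzyl ethers. Ring B is then cut at C1'–C2' and C5'–C6'.
- Ring B allows this cut because its two oxygens differ (OMe on C2', O-acyl on C4') on either side of the C3' methyl, with CO2Me on C1' next to the C6' methyl. C2'–C5' map onto a 1,1-dimethoxy-2-methyl-3-silyloxybutadiene, and C1'/C6' onto methyl but-2-ynoate.
- Forward, ring B: orthopropionate → methylketene acetal → acylketene acetal → silyloxydiene, then cycloaddition with loss of methanol closes ring B. It is the only ring made; ring A is bought as methyl orsellinate.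
- Forward, ring A: formylation at C3, benzylation, saponification. The acid is then esterified with the ring-B phenol and the benzyl ethers are removed.
- Stereochemistry: the target has no stereocentre and no stable axis, so nothing has to be controlled.

Key step: step 4

Remark: the target is achiral, so the "single enantiomer" requirement is met by the constitution alone.

**Route**

Step 1
Reactants: 1 trimethyl orthopropionate
Product: 2 1,1-dimethoxyprop-1-ene (methylketene dimethyl acetal)
Conditions: TMSOTf (1.1 equiv), i-Pr2NEt (1.3 equiv), CH2Cl2, −20 °C → rt; pentane, filter, distil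
Reagents that add atoms: none
Why: Silyl triflate ionises the orthoester to the dimethoxycarbenium ion and the hindered amine removes the α-proton, the established silyl-triflate/amine 1,2-elimination of alcohol from acetals and orthoesters; the volatile ketene acetal should distil away from the ammonium salt.

Step 2
Reactants: 2 1,1-dimethoxyprop-1-ene; 3 acetyl chloride
Product: 4 4,4-dimethoxy-3-methylbut-3-en-2-one
Conditions: Et3N, Et2O, 0 °C → rt
Reagents that add atoms: none
Why: C-Acylation of a ketene acetal by an acid chloride, in which the acyl-dimethoxycarbenium ion formed first should lose its doubly activated α-proton to Et3N and give the push–pull acylketene acetal.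

Step 3
Reactants: 4 4,4-dimethoxy-3-methylbut-3-en-2-one
Product: 5 tert-butyl[(4,4-dimethoxy-3-methylbuta-1,3-dien-2-yl)oxy]dimethylsilane (1,1-dimethoxy-2-methyl-3-silyloxybuta-1,3-diene)
Conditions: TBSOTf, Et3N, Et2O, 0 °C → rt
Reagents that add atoms: tert-butyldimethylsilyl trifluoromethanesulfonate, CC(C)(C)[Si](C)(C)OS(=O)(=O)C(F)(F)F
Why: Soft enolisation of a methyl ketone, in which O-silylation of the basic vinylogous-carbonate carbonyl is followed by deprotonation of the acetyl CH3, the only site that gives a neutral diene; this is the standard preparation of 2-silyloxybutadienes from enones.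

Step 4
Reactants: 5 silyloxydiene (1.5–2 equiv); 6 methyl but-2-ynoate
Product: 8 methyl 4-(tert-butyldimethylsilyloxy)-2-methoxy-3,6-dimethylbenzoate, via dimethoxycyclohexadiene adduct 7 (not isolated)
Conditions: toluene, 120 °C, sealed tube; then cat. PPTS, CH2Cl2, rt
Reagents that add atoms: none
Why: The electron-rich diene 5 should add to the ynoate in an asynchronous, polarised Diels–Alder reaction (in the limit a Michael addition followed by ring closure onto the dimethoxycarbenium ion), its CH2 terminus bonding to the β-carbon of 6 and its acetal carbon to the α-carbon. The closest known reaction type is the cycloaddition–aromatisation of 1,1-dialkoxy-3-silyloxybuta-1,3-dienes with acetylenic esters and quinones to give resorcinol derivatives. Ring B closes as a six-membered carbocycle in a [4+2] mode, the C5'–C6' and C1'–C2' bonds being made in the same event. Adduct 7 is a 1,4-cyclohexadiene with a ketal carbon; ionisation of one methoxy group and loss of a C5' proton (1,4-elimination of methanol) gives the arene, leaving OMe on C2' while the silyl enol ether becomes the aryl silyl ether on C4'. No stereocentre is formed. The step needs regioselectivity, and the substrate polarity secures it: C4 of the diene receives the donation of all three oxygens and is its most nucleophilic site, while the β-carbon of the ynoate is the electrophilic one.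

Step 5
Reactants: 8 methyl 4-(tert-butyldimethylsilyloxy)-2-methoxy-3,6-dimethylbenzoate
Product: 9 methyl 4-hydroxy-2-methoxy-3,6-dimethylbenzoate
Conditions: KHF2, MeOH, rt
Reagents that add atoms: none
Why: Fluoride-mediated cleavage of an aryl silyl ether (strong Si–F bond, phenoxide leaving group), a mild desilylation that should leave the methyl ester and the aryl methyl ether untouched.

Step 6
Reactants: 10 methyl orsellinate (methyl 2,4-dihydroxy-6-methylbenzoate)
Product: 12 methyl haematommate (methyl 3-formyl-2,4-dihydroxy-6-methylbenzoate), via chloro(methoxy)methyl arene 11 (not isolated)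
Conditions: Cl2CHOMe (1.2 equiv), TiCl4 (2.2 equiv), CH2Cl2, −10 → 0 °C; then ice/1 M HCl
Reagents that add atoms: dichloromethyl methyl ether, COC(Cl)Cl; water, O
Why: Rieche formylation, in which the titanium phenoxide should direct the oxocarbenium electrophile to C3, the only position ortho to both hydroxyls (C5 is flanked by the C6 methyl), and aqueous work-up hydrolyses the α-chloro ether to the doubly hydrogen-bonded aldehyde.

Step 7
Reactants: 12 methyl haematommate
Product: 13 methyl 2,4-bis(benzyloxy)-3-formyl-6-methylbenzoate
Conditions: BnBr (2.5 equiv), K2CO3, DMF, 60 °C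
Reagents that add atoms: benzyl bromide, BrCc1ccccc1
Why: Williamson etherification, for which excess carbonate in warm DMF should also alkylate the hydrogen-bonded phenols, while the non-enolisable aldehyde and the methyl ester are inert.

Step 8
Reactants: 13 methyl 2,4-bis(benzyloxy)-3-formyl-6-methylbenzoate
Product: 14 2,4-bis(benzyloxy)-3-formyl-6-methylbenzoic acid
Conditions: KOH, DMSO–H2O, 70 °C; then aq. HCl
Reagents that add atoms: potassium hydroxide, [K+].[OH-]
Why: Saponification of a di-ortho-substituted benzoate with poorly solvated hydroxide in aqueous DMSO, the usual answer to such hindered esters; the aldehyde is non-enolisable and shielded by two ortho benzyloxy groups and should survive.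

Step 9
Reactants: 14 2,4-bis(benzyloxy)-3-formyl-6-methylbenzoic acid; 9 methyl 4-hydroxy-2-methoxy-3,6-dimethylbenzoate
Product: 16 methyl 4-{[2,4-bis(benzyloxy)-3-formyl-6-methylbenzoyl]oxy}-2-methoxy-3,6-dimethylbenzoate, via mixed trifluoroacetic anhydride 15 (not isolated)
Conditions: TFAA (3 equiv), toluene, rt
Reagents that add atoms: none
Why: Trifluoroacetic-anhydride-mediated esterification through the mixed anhydride (acylium-like acyl donor), the standard way to join hindered ortho-alkoxybenzoic acids to phenols in depside synthesis; 9 has a single free hydroxyl.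

Step 10
Reactants: 16 dibenzyl-protected depside
Product: 17 2'-O-methylatranorin
Conditions: H2 (1 atm), 10% Pd/C, EtOAc, rt; stopped after uptake of 2 equiv
Reagents that add atoms: none
Why: Catalytic hydrogenolysis of aryl benzyl ethers, to which the aryl ester, methyl ester and aryl methyl ether are inert; the aldehyde, hindered and hydrogen-bonded between the two freed hydroxyls, should be reduced much more slowly.

**Compound list**

1 | trimethyl orthopropionate (1,1,1-trimethoxypropane) | CCC(OC)(OC)OC | starting material
2 | 1,1-dimethoxyprop-1-ene (methylketene dimethyl acetal) | CC=C(OC)OC | intermediate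
3 | acetyl chloride | CC(Cl)=O | starting material
4 | 4,4-dimethoxy-3-methylbut-3-en-2-one | CC(=O)C(C)=C(OC)OC | intermediate
5 | tert-butyl[(4,4-dimethoxy-3-methylbuta-1,3-dien-2-yl)oxy]dimethylsilane | COC(OC)=C(C)C(=C)O[Si](C)(C)C(C)(C)C | intermediate
6 | methyl but-2-ynoate | CC#CC(=O)OC | starting material
7 | methyl 4-(tert-butyldimethylsilyloxy)-6,6-dimethoxy-2,5-dimethylcyclohexa-1,4-diene-1-carboxylate | COC(=O)C1=C(C)CC(O[Si](C)(C)C(C)(C)C)=C(C)C1(OC)OC | intermediate (not isolated)
8 | methyl 4-(tert-butyldimethylsilyloxy)-2-methoxy-3,6-dimethylbenzoate | COC(=O)c1c(C)cc(O[Si](C)(C)C(C)(C)C)c(C)c1OC | intermediate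
9 | methyl 4-hydroxy-2-methoxy-3,6-dimethylbenzoate | COC(=O)c1c(C)cc(O)c(C)c1OC | intermediate
10 | methyl orsellinate (methyl 2,4-dihydroxy-6-methylbenzoate) | COC(=O)c1c(C)cc(O)cc1O | starting material
11 | methyl 3-[chloro(methoxy)methyl]-2,4-dihydroxy-6-methylbenzoate (racemic) | COC(=O)c1c(C)cc(O)c(C(Cl)OC)c1O | intermediate (not isolated)
12 | methyl haematommate (methyl 3-formyl-2,4-dihydroxy-6-methylbenzoate) | COC(=O)c1c(C)cc(O)c(C=O)c1O | intermediate
13 | methyl 2,4-bis(benzyloxy)-3-formyl-6-methylbenzoate | COC(=O)c1c(C)cc(OCc2ccccc2)c(C=O)c1OCc3ccccc3 | intermediate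
14 | 2,4-bis(benzyloxy)-3-formyl-6-methylbenzoic acid | Cc1cc(OCc2ccccc2)c(C=O)c(OCc3ccccc3)c1C(=O)O | intermediate
15 | 2,4-bis(benzyloxy)-3-formyl-6-methylbenzoic trifluoroacetic anhydride | Cc1cc(OCc2ccccc2)c(C=O)c(OCc3ccccc3)c1C(=O)OC(=O)C(F)(F)F | intermediate (not isolated)
16 | methyl 4-{[2,4-bis(benzyloxy)-3-formyl-6-methylbenzoyl]oxy}-2-methoxy-3,6-dimethylbenzoate | COC(=O)c1c(C)cc(OC(=O)c2c(C)cc(OCc3ccccc3)c(C=O)c2OCc4ccccc4)c(C)c1OC | intermediate
17 | 2'-O-methylatranorin | COC(=O)c1c(C)cc(OC(=O)c2c(C)cc(O)c(C=O)c2O)c(C)c1OC | target

**Summary**

Total steps: 10. Longest linear sequence: 7 steps (steps 1–5, 9, 10); steps 6–8 form the convergent ring-A branch.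

Steps most likely to fail:

1. Step 4. The cycloaddition to the β-methyl, singly activated alkyne may be slow enough that thermal breakdown or desilylation of the diene overtakes ring formation. Fallback, from 5 back to 8: the alkyne is replaced by its more reactive cumulene isomer. Diene 5 is warmed (toluene, 60–80 °C) with methyl buta-2,3-dienoate F1, a purchasable allenic ester whose conjugated C=C is a much better dienophile. The CH2 terminus of 5 should again bond to the β (central) carbon, giving racemic methyl 4-(tert-butyldimethylsilyloxy)-2,2-dimethoxy-3-methyl-6-methylidenecyclohex-3-ene-1-carboxylate F2. Catalytic DBU on crude F2 should then remove methanol by β-elimination next to the ester and move the exocyclic double bond into the ring, which gives 8.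

2. Step 2. The acylated dimethoxycarbenium intermediate may be O-demethylated by chloride (collapse towards the β-keto ester), or acetyl chloride may be diverted to ketene by the amine, before α-deprotonation occurs. Fallback, from 3 back to 4, bypassing ketene acetal 2 and step 1: acetyl chloride 3 is added to commercial 1,1-dichloroprop-1-ene under AlCl3 (CH2Cl2, 0 °C; Friedel–Crafts-type alkene acylation) to give 4,4,4-trichloro-3-methylbutan-2-one F3. Et3N removes HCl to give 4,4-dichloro-3-methylbut-3-en-2-one F4. Two addition–elimination steps with NaOMe (2 equiv, MeOH, 0 °C) then replace both vinylic chlorides by methoxy and give 4.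

3. Step 6. Electrophilic attack may divide between C3 and C5, since both are ortho to the 4-hydroxyl. Fallback, from 10 back to 12: the formyl group is introduced by directed metalation instead of electrophilic substitution. 10 is converted (NaH, MOMCl, DMF) into methyl 2,4-bis(methoxymethoxy)-6-methylbenzoate F5. The ester-tolerant amide base TMPMgCl·LiCl (THF, 0 °C) should magnesiate the ring at C3, the position held between the two coordinating acetal oxygens, and DMF then gives methyl 3-formyl-2,4-bis(methoxymethoxy)-6-methylbenzoate F6. HCl in MeOH removes both acetals to give 12.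

**Further compounds**

F1 | step 4 | methyl buta-2,3-dienoate | C=C=CC(=O)OC
F2 | step 4 | methyl 4-(tert-butyldimethylsilyloxy)-2,2-dimethoxy-3-methyl-6-methylidenecyclohex-3-ene-1-carboxylate (racemic) | COC(=O)C1C(=C)CC(O[Si](C)(C)C(C)(C)C)=C(C)C1(OC)OC
F3 | step 2 | 4,4,4-trichloro-3-methylbutan-2-one (racemic) | CC(=O)C(C)C(Cl)(Cl)Cl
F4 | step 2 | 4,4-dichloro-3-methylbut-3-en-2-one | CC(=O)C(C)=C(Cl)Cl
F5 | step 6 | methyl 2,4-bis(methoxymethoxy)-6-methylbenzoate | COCOc1cc(C)c(C(=O)OC)c(OCOC)c1
F6 | step 6 | methyl 3-formyl-2,4-bis(methoxymethoxy)-6-methylbenzoate | COCOc1cc(C)c(C(=O)OC)c(OCOC)c1C=O
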